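Carbon atoms are numbered C1 (ring-fusion carbon with the methyl), C2 and C3 (ring CH2), C4 (isopropyl carbinol), C5 (ring-fusion CH), C6 (ester carbon), C7 (CH2), C8 (methyl-bearing epoxide carbon), C9 (epoxide CH) and C10 (CH2). β is the face of the C1 methyl, α the opposite face. Compounds are numbered 1–24 in the order of the steps.

## Analysis of the target

The target 24 is a daucane sesquiterpenoid ester on a bicyclo[5.3.0]decane: a cyclopentane (C1–C5) fused through C1–C5 to a cycloheptane (C1, C5–C10), with a methyl on quaternary C1, an isopropyl carbinol at C4, a 4-hydroxybenzoate on C6 and a trisubstituted epoxide across C8 and C9. It has six stereocentres: C1, C4, C5, C6, C8 and C9. H5 is α (trans fusion), the C4 hydroxyl is β and its isopropyl α, the C6 oxygen is β (cis to the angular methyl, so H5 and H6 are both α), and the epoxide oxygen is α. C4, C5 and C6 are contiguous and lean on quaternary C1, and the C1 methyl and the C6 oxygen stand 1,3 and syn on the seven-membered ring. Sensitive groups are the acid-labile epoxide, the tertiary alcohol, the aryl ester and the free phenol; on the way, C5 can epimerise whenever C4 or C6 is a ketone, and a C6 ketone would lie β,γ to the C8=C9 alkene. The hard points are the quaternary centre next to the fusion CH, a seven-membered ring with a regiodefined trisubstituted alkene, and a trans fusion that, with an angular methyl, cannot be trusted to come from enolate protonation or equilibration. The plan reads the C1–C5 bond with its methyl and C10 as a bicyclo[3.1.0]hexane whose cyclopropane methylene is C10, C6–C7 as an oxygenated vinyl group on C5, and C8=C9 with its methyl as a propyne unit.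

## Retrosynthetic reasoning

The last operations are removal of the phenol silyl group from 23 and, before it, formation of the two C–O bonds of the epoxide from alkene 22. The epoxide is the most acid-sensitive group, so it is made after every acidic or organometallic step. In 22 the axial C1 methyl and the axial C6 acyloxy group both screen the β face of the alkene, so a peracid should come from the α face, as required.

The C6–O acyl bond is cut next, giving diol 18 and the silyl-protected acid 21 (from 19 through 20). Acylation is late because an aryl ester at C6 would not survive the organometallic addition at C4 and would be a good leaving group β to a C4 ketone. The forward step only has to distinguish the secondary C6 hydroxyl from the tertiary C4 hydroxyl.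

The C4–isopropyl bond is cut, leading through silyl ether 17 to ketone 16. Cutting here lets the ring set C4: the nucleophile must enter the cyclopentanone from the α face, opposite the β-oriented C5–C6 bond and the angular methyl. The C6 oxygen is masked as a silyl ether, a poor leaving group, because in 16 it is β to the ketone.

Ketone 16 comes from secondary alcohol 15, the protodesilylation product of 14, and the C5–H and C6–H bonds of 14 are cut together, back to allylic alcohol 13. Hydrolysing the enol ether to a C6 ketone was weighed and set aside for three reasons: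
- that ketone is β,γ-unsaturated, so any condition that equilibrates C5 also moves the alkene into conjugation;
- kinetic protonation at C5 should come from the face away from the C4 oxygen, giving the cis fusion;
- the angular methyl tilts the equilibrium towards cis as well.

In 13 the C4 hydroxyl lies on the α face, where H5 and H6 are needed, so a hydroxyl-directed cis addition of hydrogen sets both centres and leaves the C6 oxygen already protected. The silyl group on C9 is kept until then because it makes C8=C9 tetrasubstituted and unreactive.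

Alcohol 13 is the C4-desilylated form of 12, and in 12 the bonds C7–C8 and C9–C10 are cut. This opens the seven-membered ring into siloxy-vinylcyclopropane 10 and silylalkyne 11. It is the one cut that creates the seven-membered ring, the C8 methyl and the C8=C9 alkene in one convergent step, with the quaternary centre already fixed in a small rigid bicycle. The forward reaction must open the C5–C10 bond and not the fusion bond, and must orient 11 with its methyl carbon towards C7.

The two O–Si bonds of 10 are cut in turn, through 9 to hydroxy ketone 8. Two different silyl groups are used on purpose. The trimethylsilyl ether on C4 can be removed with methanolic carbonate. The triisopropylsilyl enol ether survives that, the cycloaddition and the hydrogenation, and then serves as the C6 protecting group.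

The ketone oxygen of 8 is removed to give alkyne 7 (from silylalkyne 6), and the C1–C10 and C5–C10 bonds of the cyclopropane are cut to give enynol 5. C6 and C7 are carried as an alkyne through the cyclopropanation because a zinc carbenoid is electrophilic: an acetyl group on the alkene would deactivate it, whereas an alkynyl group does not and is itself inert. The hydroxyl-directed methylene transfer sets C1 cis to the carbinol.

The C5–C6 bond is cut to alkenyl bromide 3 and alkyne 4. Bromide 3 comes from enantioselective reduction of bromoenone 2, the α-bromination product of 1. The carbinol centre made here is sacrificial: it controls C1 in step 4 and C5/C6 in step 11 and is then oxidised.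

## Alternatives that were turned down

Alternative 1: Both rings are opened at once by cutting C1–C5 and C6–C7. Forward, rhodium would open the C1–C9 bond of the cis-configured cyclopropane 5-[(1R,2R)-1-methyl-2-(prop-1-en-2-yl)cyclopropyl]pent-1-yn-3-one A2, and the tethered ynone would insert to give the dienone (8aR)-6,8a-dimethyl-2,5,8,8a-tetrahydroazulen-3(1H)-one A1.
- For: two rings and two bonds in one intramolecular step, regiochemistry fixed by the tether, C1 available from an enantioselective cyclopropanation of a cheap terpene alcohol, a C4 ketone in place and no silyl group to remove. On ring count and on steps up to the bicycle it is stronger than the chosen route.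
- Against: the bond that must open ends at quaternary C1 and gives a tertiary alkylrhodium, and the tether hangs from the cyclopropane and not from the alkene, an unusual geometry for this cycloaddition. A1 has no oxygen at C6, so the C5=C6 enone must later be oxygenated at C6 and reduced at C5 with only C1 to guide both. The doubly allylic C7 invites isomerisation to the fully conjugated dienone.
- Comparison: the chosen route closes one ring in its key step and needs more steps, but it carries the C6 oxygen through the cycloaddition and keeps an α carbinol at C4 that directs the hydrogens onto C5 and C6.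

Alternative 2: Only the five-membered ring is disconnected, at C1–C5. Forward, monovalent gold would activate the alkyne of (4R,5Z)-7-[(tert-butyldimethylsilyl)oxy]-1,1-diethoxy-6-methylhept-5-en-2-yn-4-yl 2,2-dimethylpropanoate A4. The pivalate would shift from C3 to C4 while C5 bonds to C1 (Rautenstrauch rearrangement), giving (4S,5S)-4-{[(tert-butyldimethylsilyl)oxy]methyl}-5-(diethoxymethyl)-4-methylcyclopent-2-en-1-one A3 with the C3 chirality relayed to C1.
- For: mild catalysis, a quaternary centre from an easily made propargylic carbinol, the C4 ketone already in the five-membered ring and C6 at the aldehyde level, ready to take C7 with its oxygen in place. On the C4/C6 oxygen pattern it is at least as good as the chosen route.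
- Against: the seven-membered ring is still missing and needs several further C–C bonds and a ring closure to a trisubstituted cycloheptene. Chirality transfer to a quaternary centre demands a geometrically pure trisubstituted alkene and tolerates crowding poorly. C5 of A3 is α to the ketone and β to the acetal oxygens, so it can epimerise or eliminate.
- Comparison: the chosen route makes the seven-membered ring, the C8 methyl and the C8=C9 alkene in one step. In place of the ready-made C4 ketone it offers a C4 carbinol that is used twice as a directing group before it is oxidised.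

Alternative 3: The five-membered ring is closed last, by cutting C4–C5. Forward, (6S)-6-{(3R)-3-[(tert-butyldimethylsilyl)oxy]-4-methylpentyl}-7-diazo-3,6-dimethylcyclohept-2-en-1-one A6 would lose nitrogen and the rhodium carbenoid at C5 would insert into the tertiary C4–H bond with retention. After equilibration at C5 this would give (3R,3aR,8aS)-3-[(tert-butyldimethylsilyl)oxy]-6,8a-dimethyl-3-(propan-2-yl)-2,3,3a,7,8,8a-hexahydroazulen-4(1H)-one A5.
- For: the crowded tertiary C4 centre comes from a secondary carbinol by retention, so no isopropyl addition to an enolisable ketone is needed. On C4 it is stronger than the chosen route.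
- Against: the cycloheptenone with quaternary C1 must be made first. Insertion into a methine flanked by isopropyl and a bulky silyl ether is sterically demanding and competes with insertion at C2 or C3. The trans fusion of A5 rests on an equilibration that an angular methyl does not favour. The alkene of A5 sits at C7=C8 and must be moved out of conjugation to C8=C9.
- Comparison: the chosen route builds C4 later and by addition, but the alkene is born in the right place and the ring-fusion hydrogen is delivered, not equilibrated.

Key step: step 9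

Remark: the C6 oxygen of the target is cis to the C1 methyl (6R in daucane numbering, 4R in the azulene names below), and the route is built for that configuration.

## Route

Step 1
Reactants: 1 3-methylcyclopent-2-en-1-one
Product: 2 2-bromo-3-methylcyclopent-2-en-1-one
Conditions: Br2, CH2Cl2, 0 °C; then Et3N, 0 °C to rt
Reagents that add atoms: bromine, BrBr
Why: Bromine addition to the enone and dehydrobromination with triethylamine is the standard α-bromination of enones; only the α position can end up brominated because the β carbon carries the methyl.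

Step 2
Reactants: 2 2-bromo-3-methylcyclopent-2-en-1-one
Product: 3 (R)-2-bromo-3-methylcyclopent-2-en-1-ol
Conditions: (S)-2-methyl-CBS-oxazaborolidine (0.2 equiv), BH3·SMe2, THF, −20 °C
Reagents that add atoms: none
Why: CBS reduction, in which the bromoalkenyl arm acts as the large group so that the (S)-catalyst should give the (R)-carbinol; this centre (C4) is sacrificial and later directs steps 4 and 11.

Step 3
Reactants: 3 (R)-2-bromo-3-methylcyclopent-2-en-1-ol; 4 ethynyltrimethylsilane
Product: 5 (R)-3-methyl-2-[(trimethylsilyl)ethynyl]cyclopent-2-en-1-ol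
Conditions: Pd(PPh3)2Cl2 (5 mol%), CuI (10 mol%), i-Pr2NH, THF, 60 °C
Reagents that add atoms: none
Why: Sonogashira coupling of an alkenyl bromide; the free allylic hydroxyl is tolerated, and the two alkyne carbons become C6 and C7 at the ketone oxidation level without putting an electron-withdrawing group on the alkene.

Step 4
Reactants: 5 (R)-3-methyl-2-[(trimethylsilyl)ethynyl]cyclopent-2-en-1-ol
Product: 6 (1S,2R,5R)-5-methyl-1-[(trimethylsilyl)ethynyl]bicyclo[3.1.0]hexan-2-ol
Conditions: Et2Zn, CH2I2, CH2Cl2, 0 °C to rt
Reagents that add atoms: diiodomethane, ICI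
Why: Hydroxyl-directed Simmons–Smith cyclopropanation: the zinc alkoxide delivers the methylene (C10) to the alkene face cis to the hydroxyl, which fixes quaternary C1 relative to the carbinol; the electron-rich tetrasubstituted alkene reacts while the silylalkyne is inert to the zinc carbenoid.

Step 5
Reactants: 6 (1S,2R,5R)-5-methyl-1-[(trimethylsilyl)ethynyl]bicyclo[3.1.0]hexan-2-ol
Product: 7 (1S,2R,5R)-1-ethynyl-5-methylbicyclo[3.1.0]hexan-2-ol
Conditions: K2CO3, MeOH, rt
Reagents that add atoms: none
Why: Methanolysis of the alkynyl C–Si bond under mild base; nothing else in the molecule responds to these conditions.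

Step 6
Reactants: 7 (1S,2R,5R)-1-ethynyl-5-methylbicyclo[3.1.0]hexan-2-ol
Product: 8 1-[(1R,2R,5R)-2-hydroxy-5-methylbicyclo[3.1.0]hexan-1-yl]ethan-1-one
Conditions: (Ph3P)AuNTf2 (2 mol%), H2O, 1,4-dioxane, 60 °C
Reagents that add atoms: water, O
Why: Gold-catalysed hydration of a terminal alkyne puts the oxygen on the internal carbon (C6), the position stabilised by the cyclopropyl group, and gives the methyl ketone; the hydroxyl is trans to the alkynyl group on the five-membered ring and cannot cyclise onto it.

Step 7
Reactants: 8 1-[(1R,2R,5R)-2-hydroxy-5-methylbicyclo[3.1.0]hexan-1-yl]ethan-1-one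
Product: 9 1-[(1R,2R,5R)-5-methyl-2-[(trimethylsilyl)oxy]bicyclo[3.1.0]hexan-1-yl]ethan-1-one
Conditions: Me3SiCl, imidazole, CH2Cl2, 0 °C
Reagents that add atoms: chlorotrimethylsilane, C[Si](C)(C)Cl
Why: Silylation of the secondary alcohol without enolising the ketone; the labile trimethylsilyl ether is chosen because it can later be removed without touching the enol ether.

Step 8
Reactants: 9 1-[(1R,2R,5R)-5-methyl-2-[(trimethylsilyl)oxy]bicyclo[3.1.0]hexan-1-yl]ethan-1-one
Product: 10 trimethyl{[(1R,2R,5R)-5-methyl-1-{1-[(triisopropylsilyl)oxy]ethenyl}bicyclo[3.1.0]hexan-2-yl]oxy}silane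
Conditions: LiN(i-Pr)2, THF, −78 °C; then i-Pr3SiOTf, −78 to 0 °C
Reagents that add atoms: triisopropylsilyl trifluoromethanesulfonate, CC(C)[Si](C(C)C)(C(C)C)OS(=O)(=O)C(F)(F)F
Why: The methyl group is the only enolisable position (C5 is quaternary), so enolate formation and O-silylation give a single enol ether; the triisopropylsilyl group is chosen to survive methanolysis, the cycloaddition and the hydrogenation.

Step 9
Reactants: 10 trimethyl{[(1R,2R,5R)-5-methyl-1-{1-[(triisopropylsilyl)oxy]ethenyl}bicyclo[3.1.0]hexan-2-yl]oxy}silane; 11 trimethyl(prop-1-yn-1-yl)silane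
Product: 12 triisopropyl({(3R,8aR)-6,8a-dimethyl-7-(trimethylsilyl)-3-[(trimethylsilyl)oxy]-1,2,3,5,8,8a-hexahydroazulen-4-yl}oxy)silane
Conditions: [Rh(CO)2Cl]2 (5 mol%), 11 (3 equiv), 1,2-dichloroethane, 80 °C
Reagents that add atoms: none
Why: [Rh(CO)2Cl]2 binds the enol ether alkene and inserts into the external C5–C10 bond of the strained cyclopropane, giving a rhodacycle held as a π-allyl over C5–C6–C7 with a σ bond to C10; the alkyne then inserts at the allyl terminus to form C7–C8, and C(sp2)–C(sp3) reductive elimination forms C9–C10. The closest known reaction type is the rhodium-catalysed intermolecular (5+2) cycloaddition of oxygen-substituted vinylcyclopropanes with alkynes. The seven-membered ring is closed by formal cycloaddition, two σ bonds being made between a five-carbon and a two-carbon partner through an eight-membered rhodacycle, while the cyclopentane stays intact. No stereocentre is created: C1 keeps the configuration from step 4 because none of its bonds is broken, and C4 is a spectator. Two selectivities are needed. The ring opening must take the C5–C10 bond and not the C5–C1 fusion bond; insertion next to the CH2 gives a primary alkylrhodium, the alternative a tertiary one, and C1 has no hydrogen, so β-hydride elimination from the rhodacycle is blocked. The alkyne must place its methyl carbon on C7; the trimethylsilyl group avoids the crowded first-formed C7–C8 bond and ends on C9, next to C10. The small trimethylsilyl ether on the α face keeps the approach to the C5–C10 bond open.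

Step 10
Reactants: 12 triisopropyl({(3R,8aR)-6,8a-dimethyl-7-(trimethylsilyl)-3-[(trimethylsilyl)oxy]-1,2,3,5,8,8a-hexahydroazulen-4-yl}oxy)silane
Product: 13 (3R,8aR)-6,8a-dimethyl-4-[(triisopropylsilyl)oxy]-7-(trimethylsilyl)-1,2,3,5,8,8a-hexahydroazulen-3-ol
Conditions: K2CO3, MeOH, 0 °C
Reagents that add atoms: none
Why: Methanolic carbonate cleaves the trimethylsilyl ether of a secondary alcohol within minutes, whereas the hindered triisopropylsilyl enol ether and the vinylsilane are inert; this frees the α hydroxyl needed as a directing group.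

Step 11
Reactants: 13 (3R,8aR)-6,8a-dimethyl-4-[(triisopropylsilyl)oxy]-7-(trimethylsilyl)-1,2,3,5,8,8a-hexahydroazulen-3-ol
Product: 14 (3R,3aR,4R,8aR)-6,8a-dimethyl-4-[(triisopropylsilyl)oxy]-7-(trimethylsilyl)-1,2,3,3a,4,5,8,8a-octahydroazulen-3-ol
Conditions: H2 (1 atm), [Ir(cod)(PCy3)(py)]PF6 (10 mol%), CH2Cl2, 0 °C to rt
Reagents that add atoms: none
Why: Proposed new method: hydroxyl-directed hydrogenation with this cationic iridium complex is established for tri- and tetrasubstituted alkenes next to a carbinol, including cases that set a ring-fusion hydrogen, but not for a tetrasubstituted silyl enol ether; here the α hydroxyl at C4 should bind the iridium dihydride and hold it under the α face of C5=C6, so that both hydrogens add cis from α, giving H5 α (trans fusion) and H6 α (C6 oxygen β), while the tetrasubstituted vinylsilane C8=C9 has no donor nearby and should stay; the closest known reaction type is the hydroxyl-directed iridium-catalysed hydrogenation of tetrasubstituted cyclic allylic alcohols.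

Step 12
Reactants: 14 (3R,3aR,4R,8aR)-6,8a-dimethyl-4-[(triisopropylsilyl)oxy]-7-(trimethylsilyl)-1,2,3,3a,4,5,8,8a-octahydroazulen-3-ol
Product: 15 (3R,3aR,4R,8aR)-6,8a-dimethyl-4-[(triisopropylsilyl)oxy]-1,2,3,3a,4,5,8,8a-octahydroazulen-3-ol
Conditions: CF3CO2H, CH2Cl2, 0 °C; then aq. NaHCO3
Reagents that add atoms: none
Why: Protodesilylation of a vinylsilane: ipso protonation at C9 gives a tertiary, β-silyl-stabilised cation at C8 that loses silicon, so the double bond stays at C8=C9. It is done at this stage because the triisopropylsilyl ether and the secondary alcohol tolerate brief acid, whereas the later ketone and tertiary alcohol would not.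

Step 13
Reactants: 15 (3R,3aR,4R,8aR)-6,8a-dimethyl-4-[(triisopropylsilyl)oxy]-1,2,3,3a,4,5,8,8a-octahydroazulen-3-ol
Product: 16 (3aS,4R,8aR)-6,8a-dimethyl-4-[(triisopropylsilyl)oxy]-2,3a,4,5,8,8a-hexahydroazulen-3(1H)-one
Conditions: Dess–Martin periodinane, NaHCO3, CH2Cl2, 0 °C
Reagents that add atoms: none
Why: Dess–Martin oxidation under bicarbonate buffer gives the C4 ketone without acid or base strong enough to epimerise C5 or eliminate the β-silyloxy group; the ketone is used at once.

Step 14
Reactants: 16 (3aS,4R,8aR)-6,8a-dimethyl-4-[(triisopropylsilyl)oxy]-2,3a,4,5,8,8a-hexahydroazulen-3(1H)-one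
Product: 17 (3R,3aS,4R,8aR)-6,8a-dimethyl-3-(propan-2-yl)-4-[(triisopropylsilyl)oxy]-1,2,3,3a,4,5,8,8a-octahydroazulen-3-ol
Conditions: i-PrMgCl, CeCl3, THF, −78 °C
Reagents that add atoms: isopropylmagnesium chloride, CC(C)[Mg]Cl
Why: 1,2-Addition of an organocerium reagent, whose low basicity limits enolisation, β-elimination and hydride transfer. The nucleophile should approach the cyclopentanone from the α face, anti to the β-oriented C5–C6 bond and the angular methyl, which sets C4 with hydroxyl β and isopropyl α.

Step 15
Reactants: 17 (3R,3aS,4R,8aR)-6,8a-dimethyl-3-(propan-2-yl)-4-[(triisopropylsilyl)oxy]-1,2,3,3a,4,5,8,8a-octahydroazulen-3-ol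
Product: 18 (3R,3aS,4R,8aR)-6,8a-dimethyl-3-(propan-2-yl)-1,2,3,3a,4,5,8,8a-octahydroazulene-3,4-diol
Conditions: Bu4NF, THF, rt to 40 °C
Reagents that add atoms: none
Why: Fluoride cleaves the Si–O bond of the secondary silyl ether; the tertiary alcohol, the alkene and the ring fusion are untouched.

Step 16
Reactants: 19 4-hydroxybenzoic acid
Product: 21 4-[(tert-butyldimethylsilyl)oxy]benzoic acid, via tert-butyldimethylsilyl 4-[(tert-butyldimethylsilyl)oxy]benzoate 20 (not isolated)
Conditions: t-BuMe2SiCl, imidazole, DMF, rt; then AcOH, H2O, THF, rt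
Reagents that add atoms: tert-butyldimethylsilyl chloride, CC(C)(C)[Si](C)(C)Cl
Why: Both the phenol and the acid are silylated, and the much more labile silyl ester is then hydrolysed selectively, leaving the phenol protected.

Step 17
Reactants: 18 (3R,3aS,4R,8aR)-6,8a-dimethyl-3-(propan-2-yl)-1,2,3,3a,4,5,8,8a-octahydroazulene-3,4-diol; 21 4-[(tert-butyldimethylsilyl)oxy]benzoic acid
Product: 22 (3R,3aS,4R,8aR)-3-hydroxy-6,8a-dimethyl-3-(propan-2-yl)-1,2,3,3a,4,5,8,8a-octahydroazulen-4-yl 4-[(tert-butyldimethylsilyl)oxy]benzoate
Conditions: EDC·HCl, DMAP, CH2Cl2, rt to 40 °C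
Reagents that add atoms: none
Why: Steglich esterification: the secondary C6 hydroxyl, although axial, is acylated and the tertiary C4 hydroxyl is not; the neutral conditions avoid dehydration of the tertiary alcohol.

Step 18
Reactants: 22 (3R,3aS,4R,8aR)-3-hydroxy-6,8a-dimethyl-3-(propan-2-yl)-1,2,3,3a,4,5,8,8a-octahydroazulen-4-yl 4-[(tert-butyldimethylsilyl)oxy]benzoate
Product: 23 (3R,3aS,4R,6R,7S,8aR)-6,7-epoxy-3-hydroxy-6,8a-dimethyl-3-(propan-2-yl)decahydroazulen-4-yl 4-[(tert-butyldimethylsilyl)oxy]benzoate
Conditions: m-CPBA, NaHCO3, CH2Cl2, 0 °C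
Reagents that add atoms: 3-chloroperoxybenzoic acid, OOC(=O)c1cccc(Cl)c1
Why: Peracid epoxidation of the only alkene: the β face of C8=C9 is screened by the axial C1 methyl and the axial C6 acyloxy group, so oxygen should be delivered to the α face, setting C8 and C9. Bicarbonate keeps the acid by-product from opening the epoxide.

Step 19
Reactants: 23 (3R,3aS,4R,6R,7S,8aR)-6,7-epoxy-3-hydroxy-6,8a-dimethyl-3-(propan-2-yl)decahydroazulen-4-yl 4-[(tert-butyldimethylsilyl)oxy]benzoate
Product: 24 (3R,3aS,4R,6R,7S,8aR)-6,7-epoxy-3-hydroxy-6,8a-dimethyl-3-(propan-2-yl)decahydroazulen-4-yl 4-hydroxybenzoate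
Conditions: Bu4NF, AcOH, THF, 0 °C
Reagents that add atoms: none
Why: Fluoride removes the aryl silyl ether within minutes; acetic acid buffers the phenoxide so that the aryl ester and the epoxide survive.

## Compound list

1 | 3-methylcyclopent-2-en-1-one | CC1=CC(=O)CC1 | starting material
2 | 2-bromo-3-methylcyclopent-2-en-1-one | CC1=C(Br)C(=O)CC1 | intermediate
3 | (R)-2-bromo-3-methylcyclopent-2-en-1-ol | O[C@@H]1CCC(C)=C1Br | intermediate
4 | ethynyltrimethylsilane | C#C[Si](C)(C)C | starting material
5 | (R)-3-methyl-2-[(trimethylsilyl)ethynyl]cyclopent-2-en-1-ol | C[Si](C)(C)C#CC1=C(C)CC[C@H]1O | intermediate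
6 | (1S,2R,5R)-5-methyl-1-[(trimethylsilyl)ethynyl]bicyclo[3.1.0]hexan-2-ol | C[Si](C)(C)C#C[C@]12C[C@@]1(C)CC[C@H]2O | intermediate
7 | (1S,2R,5R)-1-ethynyl-5-methylbicyclo[3.1.0]hexan-2-ol | C#C[C@]12C[C@@]1(C)CC[C@H]2O | intermediate
8 | 1-[(1R,2R,5R)-2-hydroxy-5-methylbicyclo[3.1.0]hexan-1-yl]ethan-1-one | CC(=O)[C@]12C[C@@]1(C)CC[C@H]2O | intermediate
9 | 1-[(1R,2R,5R)-5-methyl-2-[(trimethylsilyl)oxy]bicyclo[3.1.0]hexan-1-yl]ethan-1-one | CC(=O)[C@]12C[C@@]1(C)CC[C@H]2O[Si](C)(C)C | intermediate
10 | trimethyl{[(1R,2R,5R)-5-methyl-1-{1-[(triisopropylsilyl)oxy]ethenyl}bicyclo[3.1.0]hexan-2-yl]oxy}silane | C=C(O[Si](C(C)C)(C(C)C)C(C)C)[C@]12C[C@@]1(C)CC[C@H]2O[Si](C)(C)C | intermediate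
11 | trimethyl(prop-1-yn-1-yl)silane | CC#C[Si](C)(C)C | starting material
12 | triisopropyl({(3R,8aR)-6,8a-dimethyl-7-(trimethylsilyl)-3-[(trimethylsilyl)oxy]-1,2,3,5,8,8a-hexahydroazulen-4-yl}oxy)silane | C[Si](C)(C)O[C@@H]1CC[C@]2(C)CC([Si](C)(C)C)=C(C)CC(O[Si](C(C)C)(C(C)C)C(C)C)=C12 | intermediate
13 | (3R,8aR)-6,8a-dimethyl-4-[(triisopropylsilyl)oxy]-7-(trimethylsilyl)-1,2,3,5,8,8a-hexahydroazulen-3-ol | O[C@@H]1CC[C@]2(C)CC([Si](C)(C)C)=C(C)CC(O[Si](C(C)C)(C(C)C)C(C)C)=C12 | intermediate
14 | (3R,3aR,4R,8aR)-6,8a-dimethyl-4-[(triisopropylsilyl)oxy]-7-(trimethylsilyl)-1,2,3,3a,4,5,8,8a-octahydroazulen-3-ol | O[C@@H]1CC[C@]2(C)CC([Si](C)(C)C)=C(C)C[C@@H](O[Si](C(C)C)(C(C)C)C(C)C)[C@H]21 | intermediate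
15 | (3R,3aR,4R,8aR)-6,8a-dimethyl-4-[(triisopropylsilyl)oxy]-1,2,3,3a,4,5,8,8a-octahydroazulen-3-ol | O[C@@H]1CC[C@]2(C)CC=C(C)C[C@@H](O[Si](C(C)C)(C(C)C)C(C)C)[C@H]21 | intermediate
16 | (3aS,4R,8aR)-6,8a-dimethyl-4-[(triisopropylsilyl)oxy]-2,3a,4,5,8,8a-hexahydroazulen-3(1H)-one | O=C1CC[C@]2(C)CC=C(C)C[C@@H](O[Si](C(C)C)(C(C)C)C(C)C)[C@H]21 | intermediate
17 | (3R,3aS,4R,8aR)-6,8a-dimethyl-3-(propan-2-yl)-4-[(triisopropylsilyl)oxy]-1,2,3,3a,4,5,8,8a-octahydroazulen-3-ol | CC(C)[C@]1(O)CC[C@]2(C)CC=C(C)C[C@@H](O[Si](C(C)C)(C(C)C)C(C)C)[C@H]21 | intermediate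
18 | (3R,3aS,4R,8aR)-6,8a-dimethyl-3-(propan-2-yl)-1,2,3,3a,4,5,8,8a-octahydroazulene-3,4-diol | CC(C)[C@]1(O)CC[C@]2(C)CC=C(C)C[C@@H](O)[C@H]21 | intermediate
19 | 4-hydroxybenzoic acid | OC(=O)c1ccc(O)cc1 | starting material
20 | tert-butyldimethylsilyl 4-[(tert-butyldimethylsilyl)oxy]benzoate | CC(C)(C)[Si](C)(C)OC(=O)c1ccc(O[Si](C)(C)C(C)(C)C)cc1 | intermediate
21 | 4-[(tert-butyldimethylsilyl)oxy]benzoic acid | OC(=O)c1ccc(O[Si](C)(C)C(C)(C)C)cc1 | intermediate
22 | (3R,3aS,4R,8aR)-3-hydroxy-6,8a-dimethyl-3-(propan-2-yl)-1,2,3,3a,4,5,8,8a-octahydroazulen-4-yl 4-[(tert-butyldimethylsilyl)oxy]benzoate | CC(C)[C@]1(O)CC[C@]2(C)CC=C(C)C[C@@H](OC(=O)c3ccc(O[Si](C)(C)C(C)(C)C)cc3)[C@H]21 | intermediate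
23 | (3R,3aS,4R,6R,7S,8aR)-6,7-epoxy-3-hydroxy-6,8a-dimethyl-3-(propan-2-yl)decahydroazulen-4-yl 4-[(tert-butyldimethylsilyl)oxy]benzoate | CC(C)[C@]1(O)CC[C@]2(C)C[C@@H]3O[C@]3(C)C[C@@H](OC(=O)c3ccc(O[Si](C)(C)C(C)(C)C)cc3)[C@H]21 | intermediate
24 | (3R,3aS,4R,6R,7S,8aR)-6,7-epoxy-3-hydroxy-6,8a-dimethyl-3-(propan-2-yl)decahydroazulen-4-yl 4-hydroxybenzoate | CC(C)[C@]1(O)CC[C@]2(C)C[C@@H]3O[C@]3(C)C[C@@H](OC(=O)c3ccc(O)cc3)[C@H]21 | target

## Step count and least certain steps

Total step count: 19. Longest linear sequence: 18 steps (1 to 24 through steps 1–15 and 17–19); step 16 is the one-step side branch.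

Step 11 (proposed new method). The likely failures are:
- no turnover, because the alkene is tetrasubstituted and carries a bulky silyloxy group;
- acid-induced loss of the enol ether;
- isomerisation of the allylic alcohol to the ketone, which would scramble C5;
- loss of silicon from C9 followed by reduction of C8=C9.

The fallback uses known reactions, sets out from 13 and comes back at 16. Dess–Martin oxidation of the allylic alcohol would give the β-silyloxy enone (8aR)-6,8a-dimethyl-4-[(triisopropylsilyl)oxy]-7-(trimethylsilyl)-2,5,8,8a-tetrahydroazulen-3(1H)-one F1, in which C4 is planar and no longer screens the α face. Heterogeneous hydrogenation (H2, Pd/C, ethyl acetate) should then add to C5=C6 from the face opposite the angular methyl and give (3aS,4R,8aR)-6,8a-dimethyl-4-[(triisopropylsilyl)oxy]-7-(trimethylsilyl)-2,3a,4,5,8,8a-hexahydroazulen-3(1H)-one F2. Brief CF3CO2H at 0 °C removes the C9 silyl group and gives 16.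

Step 9 (key step). The likely failures are:
- slow opening of a cyclopropane whose two reacting carbons are fully substituted;
- rearrangement of the vinylcyclopropane to a cyclopentene or ring-opened diene;
- the opposite alkyne orientation;
- alkyne oligomerisation.

The fallback keeps the same two bonds but makes them intramolecularly through a temporary silicon tether, setting out from 8 and coming back at 13. Silylation of 8 with chloro(dimethyl)(prop-1-yn-1-yl)silane and imidazole would give 1-[(1R,2R,5R)-2-{[dimethyl(prop-1-yn-1-yl)silyl]oxy}-5-methylbicyclo[3.1.0]hexan-1-yl]ethan-1-one F3. Enolisation with LiN(i-Pr)2 and trapping with i-Pr3SiOTf would give dimethyl(prop-1-yn-1-yl){[(1R,2R,5R)-5-methyl-1-{1-[(triisopropylsilyl)oxy]ethenyl}bicyclo[3.1.0]hexan-2-yl]oxy}silane F4. [Rh(CO)2Cl]2 would then form C7–C8 and C9–C10 with the tether holding the silicon-bearing alkyne carbon next to C10, giving the O4,C9-dimethylsilylene-bridged hexahydroazulene F5. MeLi opens the Si–O bond, which turns the tether silicon into the C9 trimethylsilyl group and frees the C4 hydroxyl, giving 13.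

Step 14. The likely failures are enolisation towards C5 (epimerisation to the cis-fused ketone, which the angular methyl may favour, or loss of the β-silyloxy group) and hydride transfer from the branched reagent. The fallback sets out from 16 and comes back at 17. Isopropenylmagnesium bromide with CeCl3, less hindered and unable to transfer a β-hydride, would give (3S,3aS,4R,8aR)-6,8a-dimethyl-3-(prop-1-en-2-yl)-4-[(triisopropylsilyl)oxy]-1,2,3,3a,4,5,8,8a-octahydroazulen-3-ol F6. Hydrogenation with RhCl(PPh3)3 then reduces the 1,1-disubstituted alkene in preference to the trisubstituted ring alkene and gives 17.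

Step 18. The likely failures are poor facial selectivity, if the seven-membered ring adopts a conformation that exposes the β face, and acid opening of the epoxide. The fallback sets out from 22 and comes back at 23, and it inverts the facial outcome of a direct epoxidation. N-Bromosuccinimide in aqueous acetone forms the bromonium ion on the face a peracid prefers, and water opens it anti at tertiary C8 to give the bromohydrin 7-bromo-3,6-dihydroxy-6,8a-dimethyl-3-(propan-2-yl)decahydroazulen-4-yl 4-[(tert-butyldimethylsilyl)oxy]benzoate (azulene numbering, 6-hydroxyl α, 7-bromine β) F7. K2CO3 in acetonitrile then closes the α epoxide 23.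

Step 3. The likely failures are slow oxidative addition into a hindered, electron-rich alkenyl bromide and homocoupling of the alkyne. The fallback changes the order, setting out from 2 and coming back at 5. The activated bromoenone 2 is coupled with 4 under the same catalysts to give 3-methyl-2-[(trimethylsilyl)ethynyl]cyclopent-2-en-1-one F8, and CBS reduction with the (S)-catalyst then gives 5.

Further compounds

F1 | step 11 | (8aR)-6,8a-dimethyl-4-[(triisopropylsilyl)oxy]-7-(trimethylsilyl)-2,5,8,8a-tetrahydroazulen-3(1H)-one | O=C1CC[C@]2(C)CC([Si](C)(C)C)=C(C)CC(O[Si](C(C)C)(C(C)C)C(C)C)=C12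
F2 | step 11 | (3aS,4R,8aR)-6,8a-dimethyl-4-[(triisopropylsilyl)oxy]-7-(trimethylsilyl)-2,3a,4,5,8,8a-hexahydroazulen-3(1H)-one | O=C1CC[C@]2(C)CC([Si](C)(C)C)=C(C)C[C@@H](O[Si](C(C)C)(C(C)C)C(C)C)[C@H]21
F3 | step 9 | 1-[(1R,2R,5R)-2-{[dimethyl(prop-1-yn-1-yl)silyl]oxy}-5-methylbicyclo[3.1.0]hexan-1-yl]ethan-1-one | CC(=O)[C@]12C[C@@]1(C)CC[C@H]2O[Si](C)(C)C#CC
F4 | step 9 | dimethyl(prop-1-yn-1-yl){[(1R,2R,5R)-5-methyl-1-{1-[(triisopropylsilyl)oxy]ethenyl}bicyclo[3.1.0]hexan-2-yl]oxy}silane | C=C(O[Si](C(C)C)(C(C)C)C(C)C)[C@]12C[C@@]1(C)CC[C@H]2O[Si](C)(C)C#CC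
F5 | step 9 | O4,C9-dimethylsilylene-bridged hexahydroazulene (cycloadduct of F4, triisopropylsilyl enol ether at C6) | C[Si]3(C)O[C@@H]1CC[C@]2(C)CC3=C(C)CC(O[Si](C(C)C)(C(C)C)C(C)C)=C12
F6 | step 14 | (3S,3aS,4R,8aR)-6,8a-dimethyl-3-(prop-1-en-2-yl)-4-[(triisopropylsilyl)oxy]-1,2,3,3a,4,5,8,8a-octahydroazulen-3-ol | C=C(C)[C@]1(O)CC[C@]2(C)CC=C(C)C[C@@H](O[Si](C(C)C)(C(C)C)C(C)C)[C@H]21
F7 | step 18 | 7-bromo-3,6-dihydroxy-6,8a-dimethyl-3-(propan-2-yl)decahydroazulen-4-yl 4-[(tert-butyldimethylsilyl)oxy]benzoate (6-hydroxyl α, 7-bromine β) | CC(C)[C@]1(O)CC[C@]2(C)C[C@@H](Br)[C@@](O)(C)C[C@@H](OC(=O)c3ccc(O[Si](C)(C)C(C)(C)C)cc3)[C@H]21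
F8 | step 3 | 3-methyl-2-[(trimethylsilyl)ethynyl]cyclopent-2-en-1-one | CC1=C(C#C[Si](C)(C)C)C(=O)CC1
A1 | alternative 1 | (8aR)-6,8a-dimethyl-2,5,8,8a-tetrahydroazulen-3(1H)-one | O=C1CC[C@]2(C)CC=C(C)CC=C12
A2 | alternative 1 | 5-[(1R,2R)-1-methyl-2-(prop-1-en-2-yl)cyclopropyl]pent-1-yn-3-one | C#CC(=O)CC[C@]1(C)C[C@@H]1C(C)=C
A3 | alternative 2 | (4S,5S)-4-{[(tert-butyldimethylsilyl)oxy]methyl}-5-(diethoxymethyl)-4-methylcyclopent-2-en-1-one | O=C1C=C[C@](C)(CO[Si](C)(C)C(C)(C)C)[C@H]1C(OCC)OCC
A4 | alternative 2 | (4R,5Z)-7-[(tert-butyldimethylsilyl)oxy]-1,1-diethoxy-6-methylhept-5-en-2-yn-4-yl 2,2-dimethylpropanoate | CCOC(OCC)C#C[C@H](OC(=O)C(C)(C)C)/C=C(/C)CO[Si](C)(C)C(C)(C)C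
A5 | alternative 3 | (3R,3aR,8aS)-3-[(tert-butyldimethylsilyl)oxy]-6,8a-dimethyl-3-(propan-2-yl)-2,3,3a,7,8,8a-hexahydroazulen-4(1H)-one | CC(C)[C@]1(O[Si](C)(C)C(C)(C)C)CC[C@]2(C)CCC(C)=CC(=O)[C@H]21
A6 | alternative 3 | (6S)-6-{(3R)-3-[(tert-butyldimethylsilyl)oxy]-4-methylpentyl}-7-diazo-3,6-dimethylcyclohept-2-en-1-one | CC(C)[C@H](O[Si](C)(C)C(C)(C)C)CC[C@]1(C)CCC(C)=CC(=O)C1=[N+]=[N-]
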